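**Plan**
- Retrosynthetic cuts: first the depside ester bond between O4 of ring A and the ring B carbonyl, then the C1'–carboxyl bond of ring B, then ring B itself along C4'–C5', C6'–C1' and C3'–C4'; on ring A only the C5–CH3 bond.
- Forward order: a four-membered chloro enone is made from dichloroketene and propyne, and it closes ring B with 1-methoxypropyne in one thermal cascade. The single ring CH (C1') is then brominated and carboxylated, and ring A (atraric acid, C-methylated at C5) is esterified on O4 last.
- Enabling feature: ring B carries C4'–OH, C5'–CH3 and C6'–OCH3 in a row (phenol, alkyl, alkoxy), flanked by C3'–Cl and C2'–CH3, with C1' able to start as CH. This is the pattern a vinylketene/ynol ether benzannulation writes directly.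
- Stereochemistry: the target has no stereocentre and no stereogenic double bond; the CHCl centre of the cyclobutenone is used racemic and vanishes on aromatization.

Key step: step 4

Remark: primed locants refer to ring B (C1' bears the ester carbonyl); the E geometries written for the transient ketenes are those expected from outward rotation of chlorine and are not carried into any isolated compound.

**Route**

Step 1
Reactants: 1 trichloroacetyl chloride; 2 propyne
Product: 4 4,4-dichloro-3-methylcyclobut-2-en-1-one, via dichloroketene 3 (not isolated)
Conditions: Zn–Cu couple, Et2O/DME, propyne (excess, dry-ice condenser), slow addition of 1, 0 °C to rt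
Reagents that add atoms: none
Why: Zinc dechlorination of 1 releases dichloroketene, whose electrophilic central carbon bonds to the terminal carbon of propyne in a ketene–alkyne (2+2) cycloaddition, the standard entry to 3-alkyl-4,4-dichlorocyclobutenones.

Step 2
Reactants: 4 4,4-dichloro-3-methylcyclobut-2-en-1-one
Product: 5 4-chloro-3-methylcyclobut-2-en-1-one (racemic)
Conditions: Zn dust (1.0 equiv), AcOH, TMEDA, EtOH, −10 to 0 °C, stopped at the monochloride
Reagents that add atoms: none
Why: Zinc/acetic acid reductive dehalogenation of an α,α-dichloroketone removes the first chlorine more readily than the second, so one equivalent of zinc at low temperature should stop at the α-monochloroketone, whose CHCl centre forms as a racemate by protonation of the zinc enolate.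

Step 3
Reactants: 6 chloroacetaldehyde dimethyl acetal
Product: 8 1-methoxyprop-1-yne, via sodium methoxyacetylide 7 (not isolated)
Conditions: NaNH2 (3 equiv), liquid NH3, −33 °C; then MeI, −33 °C; distillation
Reagents that add atoms: iodomethane, CI
Why: Twofold elimination (methanol, then hydrogen chloride) with sodium amide gives the alkynyl ether as its sodium acetylide, which is C-methylated in the same flask, the standard acetylide alkylation route to 1-alkoxy-1-alkynes.

Step 4
Reactants: 5 4-chloro-3-methylcyclobut-2-en-1-one; 8 1-methoxyprop-1-yne
Product: 13 2-chloro-5-methoxy-3,6-dimethylphenol, via chlorovinylketene 9 (not isolated), via vinylcyclobutenone 10 (not isolated), via dienylketene 11 (not isolated), via chlorodienone 12 (not isolated)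
Conditions: 8 (2 equiv), toluene, 80 °C then 110 °C, sealed tube
Reagents that add atoms: none
Why: Proposed new method: conrotatory four-electron opening of 5, with chlorine rotating outward, should give the (E)-(2-chlorovinyl)ketene 9, whose ketene carbon is attacked by the methyl-bearing, nucleophilic carbon of ynol ether 8 in a (2+2) cycloaddition that forms C4'–C5' and C6'–C1' and gives vinylcyclobutenone 10. A second four-electron opening turns 10 into dienylketene 11, which closes ring B between the ketene carbon and the chlorovinyl terminus (C3'–C4') by a thermal disrotatory six-electron electrocyclization, and the 6-chlorodienone 12 so formed still has a hydrogen on the chlorinated carbon and should enolize to phenol 13 with the chlorine kept. The closest known reaction type is the Danheiser benzannulation of 3-alkylcyclobutenones with alkoxyalkynes, and the thermal opening of 4-chlorocyclobutenones to chlorovinylketenes is also known; what is untested is the combination, in which a 4-chloro substituent is carried through the whole cascade into the arene. The only ring that persists is the six-membered carbocycle, closed by 6π electrocyclization, and no stereocentre survives, since the CHCl centres of 5 and 12 and the ring CH of 10 are flattened on aromatization. The selectivity needed is the orientation of the (2+2) step, and the oxygen-polarized triple bond of 8 secures it by making the methyl-bearing carbon the one that bonds to the ketene carbon, so that OCH3 ends meta to OH with CH3 between them and the unsubstituted carbon becomes C1'. A methyl ynol ether is chosen because it has no β-hydrogen and so cannot fragment to a ketene by retro-ene reaction at the temperature of the cascade.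

Step 5
Reactants: 13 2-chloro-5-methoxy-3,6-dimethylphenol
Product: 14 (2-chloro-5-methoxy-3,6-dimethylphenoxy)tri(propan-2-yl)silane
Conditions: i-Pr3SiOTf, 2,6-lutidine, CH2Cl2, 0 °C to rt
Reagents that add atoms: triisopropylsilyl trifluoromethanesulfonate, CC(C)[Si](OS(=O)(=O)C(F)(F)F)(C(C)C)C(C)C
Why: O-silylation of a di-ortho-substituted phenol with a silyl triflate and a hindered pyridine base is routine, and the triisopropylsilyl ether tolerates the bromination, butyllithium and acyl chloride formation that follow.

Step 6
Reactants: 14 (2-chloro-5-methoxy-3,6-dimethylphenoxy)tri(propan-2-yl)silane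
Product: 15 (4-bromo-2-chloro-5-methoxy-3,6-dimethylphenoxy)tri(propan-2-yl)silane
Conditions: NBS, MeCN, 0 °C to rt, dark
Reagents that add atoms: N-bromosuccinimide, O=C1CCC(=O)N1Br
Why: Electrophilic aromatic bromination can only go to the single ring CH (C1'), which is para to the silyloxy and ortho to the methoxy group, and the polar, light-free medium suppresses benzylic bromination.

Step 7
Reactants: 15 (4-bromo-2-chloro-5-methoxy-3,6-dimethylphenoxy)tri(propan-2-yl)silane
Product: 18 3-chloro-6-methoxy-2,5-dimethyl-4-{[tri(propan-2-yl)silyl]oxy}benzoic acid, via aryllithium 16 (not isolated), via lithium carboxylate 17 (not isolated)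
Conditions: n-BuLi, THF, −78 °C; CO2 (gas), −78 °C to rt; aq. HCl
Reagents that add atoms: carbon dioxide, O=C=O
Why: Bromine–lithium exchange at −78 °C is far faster than chlorine–lithium exchange or benzylic deprotonation, the lithium sits meta to chlorine so no aryne can form, and carboxylation of an aryllithium with carbon dioxide is standard.

Step 8
Reactants: 19 methyl 2,4-dihydroxy-3,6-dimethylbenzoate (atraric acid)
Product: 21 methyl 3-formyl-4,6-dihydroxy-2,5-dimethylbenzoate (formyl at C5 in the numbering of 19), via chloro ether 20 (not isolated)
Conditions: Cl2CHOMe, TiCl4, CH2Cl2, 0 °C to rt; H2O work-up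
Reagents that add atoms: dichloromethyl methyl ether, COC(Cl)Cl; water, O
Why: Rieche formylation, with titanium tetrachloride bound to the phenol, delivers the electrophile to the one free ring position (ortho to the 4-hydroxyl and para to the 2-hydroxyl), and hydrolysis of the α-chloro ether on work-up gives the aldehyde.

Step 9
Reactants: 21 methyl 3-formyl-4,6-dihydroxy-2,5-dimethylbenzoate
Product: 22 methyl 2,4-dihydroxy-3,5,6-trimethylbenzoate
Conditions: Et3SiH (excess), CF3CO2H, rt
Reagents that add atoms: none
Why: Ionic hydrogenation with a silane in trifluoroacetic acid takes an aryl aldehyde that has ortho and para hydroxyl groups down to the methyl group through the stabilized benzylic cation, leaving the methyl ester untouched.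

Step 10
Reactants: 18 3-chloro-6-methoxy-2,5-dimethyl-4-{[tri(propan-2-yl)silyl]oxy}benzoic acid; 22 methyl 2,4-dihydroxy-3,5,6-trimethylbenzoate
Product: 25 methyl 4-{[3-chloro-6-methoxy-2,5-dimethyl-4-(triisopropylsilyloxy)benzoyl]oxy}-2-hydroxy-3,5,6-trimethylbenzoate, via acid chloride 23 (not isolated), via sodium phenoxide 24 (not isolated)
Conditions: 18, (COCl)2, cat. DMF, CH2Cl2, 0 °C to rt, evaporate; 22, NaH (1.0 equiv), THF, 0 °C; then crude 23, THF, 0 to 50 °C
Reagents that add atoms: none
Why: Acylation of a phenoxide by an aroyl chloride (nucleophilic acyl substitution) is the most forcing simple esterification for a di-ortho-substituted acid, and one equivalent of base deprotonates only the more acidic, non-chelated 4-hydroxyl of 22, so the ester should form at O4 while the hydrogen-bonded 2-hydroxyl stays free.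

Step 11
Reactants: 25 methyl 4-{[3-chloro-6-methoxy-2,5-dimethyl-4-(triisopropylsilyloxy)benzoyl]oxy}-2-hydroxy-3,5,6-trimethylbenzoate
Product: 26 methyl 4-[(3-chloro-4-hydroxy-6-methoxy-2,5-dimethylbenzoyl)oxy]-2-hydroxy-3,5,6-trimethylbenzoate (target)
Conditions: Bu4NF, AcOH, THF, 0 °C to rt
Reagents that add atoms: none
Why: Fluoride-mediated cleavage of an aryl silyl ether, buffered with acetic acid, frees the 4'-hydroxyl without exposing the hindered aryl ester or the methyl ester to basic fluoride or free phenoxide.

**Compound list**

1 | trichloroacetyl chloride | ClC(Cl)(Cl)C(Cl)=O | starting material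
2 | propyne | CC#C | starting material
3 | dichloroketene | O=C=C(Cl)Cl | intermediate
4 | 4,4-dichloro-3-methylcyclobut-2-en-1-one | O=C1C=C(C)C1(Cl)Cl | intermediate
5 | 4-chloro-3-methylcyclobut-2-en-1-one (racemic) | O=C1C=C(C)C1Cl | intermediate
6 | chloroacetaldehyde dimethyl acetal (2-chloro-1,1-dimethoxyethane) | COC(CCl)OC | starting material
7 | sodium methoxyacetylide | COC#[C-].[Na+] | intermediate
8 | 1-methoxyprop-1-yne | CC#COC | intermediate
9 | (3E)-4-chloro-3-methylbuta-1,3-dien-1-one (chlorovinylketene) | O=C=C/C(C)=C/Cl | intermediate
10 | 4-[(E)-1-chloroprop-1-en-2-yl]-3-methoxy-2-methylcyclobut-2-en-1-one (racemic) | COC1=C(C)C(=O)C1/C(C)=C/Cl | intermediate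
11 | (3E,5E)-6-chloro-3-methoxy-2,5-dimethylhexa-1,3,5-trien-1-one (dienylketene) | O=C=C(C)/C(OC)=C\C(C)=C\Cl | intermediate
12 | 6-chloro-3-methoxy-2,5-dimethylcyclohexa-2,4-dien-1-one (racemic) | COC1=C(C)C(=O)C(Cl)C(C)=C1 | intermediate
13 | 2-chloro-5-methoxy-3,6-dimethylphenol | COc1cc(C)c(Cl)c(O)c1C | intermediate
14 | (2-chloro-5-methoxy-3,6-dimethylphenoxy)tri(propan-2-yl)silane | COc1cc(C)c(Cl)c(O[Si](C(C)C)(C(C)C)C(C)C)c1C | intermediate
15 | (4-bromo-2-chloro-5-methoxy-3,6-dimethylphenoxy)tri(propan-2-yl)silane | COc1c(Br)c(C)c(Cl)c(O[Si](C(C)C)(C(C)C)C(C)C)c1C | intermediate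
16 | [3-chloro-6-methoxy-2,5-dimethyl-4-(triisopropylsilyloxy)phenyl]lithium | COc1c([Li])c(C)c(Cl)c(O[Si](C(C)C)(C(C)C)C(C)C)c1C | intermediate
17 | lithium 3-chloro-6-methoxy-2,5-dimethyl-4-(triisopropylsilyloxy)benzoate | COc1c(C(=O)[O-])c(C)c(Cl)c(O[Si](C(C)C)(C(C)C)C(C)C)c1C.[Li+] | intermediate
18 | 3-chloro-6-methoxy-2,5-dimethyl-4-{[tri(propan-2-yl)silyl]oxy}benzoic acid | COc1c(C(=O)O)c(C)c(Cl)c(O[Si](C(C)C)(C(C)C)C(C)C)c1C | intermediate
19 | methyl 2,4-dihydroxy-3,6-dimethylbenzoate (atraric acid) | COC(=O)c1c(C)cc(O)c(C)c1O | starting material
20 | methyl 3-[chloro(methoxy)methyl]-4,6-dihydroxy-2,5-dimethylbenzoate (racemic) | COC(=O)c1c(C)c(C(Cl)OC)c(O)c(C)c1O | intermediate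
21 | methyl 3-formyl-4,6-dihydroxy-2,5-dimethylbenzoate | COC(=O)c1c(C)c(C=O)c(O)c(C)c1O | intermediate
22 | methyl 2,4-dihydroxy-3,5,6-trimethylbenzoate | COC(=O)c1c(C)c(C)c(O)c(C)c1O | intermediate
23 | 3-chloro-6-methoxy-2,5-dimethyl-4-(triisopropylsilyloxy)benzoyl chloride | COc1c(C(=O)Cl)c(C)c(Cl)c(O[Si](C(C)C)(C(C)C)C(C)C)c1C | intermediate
24 | sodium 3-hydroxy-4-(methoxycarbonyl)-2,5,6-trimethylphenoxide | COC(=O)c1c(C)c(C)c([O-])c(C)c1O.[Na+] | intermediate
25 | methyl 4-{[3-chloro-6-methoxy-2,5-dimethyl-4-(triisopropylsilyloxy)benzoyl]oxy}-2-hydroxy-3,5,6-trimethylbenzoate | COC(=O)c1c(C)c(C)c(OC(=O)c2c(C)c(Cl)c(O[Si](C(C)C)(C(C)C)C(C)C)c(C)c2OC)c(C)c1O | intermediate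
26 | methyl 4-[(3-chloro-4-hydroxy-6-methoxy-2,5-dimethylbenzoyl)oxy]-2-hydroxy-3,5,6-trimethylbenzoate | COC(=O)c1c(C)c(C)c(OC(=O)c2c(C)c(Cl)c(O)c(C)c2OC)c(C)c1O | target

**Count and risks**

Total step count: 11. Longest linear sequence: 8 steps (steps 1, 2, 4, 5, 6, 7, 10, 11).

1. Step 4 (proposed new method). Three things could go wrong. The chlorovinylketene may dimerize, or acylate phenol already formed, before the ynol ether captures it. The cascade may stall at the vinylcyclobutenone. The chlorodienone may lose chloride by ionization instead of enolizing. The fallback uses established chemistry and sets out from 4. Exhaustive dechlorination with excess Zn dust, TMEDA and AcOH in EtOH should give 3-methylcyclobut-2-en-1-one F1. Heating F1 with 8 in toluene at 80 °C, the established benzannulation of a 3-alkylcyclobutenone with an alkoxyalkyne, should give 3-methoxy-2,5-dimethylphenol F2. Amine-catalysed ortho-selective chlorination of F2 (SO2Cl2, catalytic diisobutylamine, toluene) should then place chlorine at the position ortho to the hydroxyl and para to the methoxy group. This returns to the route at 13.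

2. Step 2. The zinc dienolate may be protonated at the unchlorinated α-carbon, which moves the double bond and leaves a vinylic chlorine. Reduction may also run on to the chlorine-free cyclobutenone, and the volatile, heat-sensitive product may be lost on isolation. The fallback sets out from 4 and carries both chlorines through the ring construction. Heating 4 with 8 in toluene should give 6,6-dichloro-3-methoxy-2,5-dimethylcyclohexa-2,4-dien-1-one F3, a blocked dienone that cannot enolize. Reductive aromatization of F3 with Zn dust in AcOH at rt can remove only one chlorine and returns to the route at 13. Dechlorination is thereby deferred to a stage with a single possible outcome.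

3. Step 10. Acyl transfer between a carbonyl flanked by two ortho substituents and a phenoxide flanked by two methyl groups may be slow. Hydrolysis of the acid chloride, acylation at the 2-oxygen or silyl transfer to the phenoxide could then compete. The fallback sets out from 18 and 22 and changes the mechanism from base-mediated addition–elimination to an acid-mediated acylium pathway. Trifluoroacetic anhydride in toluene at rt should convert 18 into the mixed anhydride 3-chloro-6-methoxy-2,5-dimethyl-4-(triisopropylsilyloxy)benzoic trifluoroacetic anhydride F4. F4 ionizes to a linear acylium ion, stabilized by the ortho-methoxy and para-silyloxy groups and no longer shielded by its ortho substituents. The neutral 4-hydroxyl of 22 captures it, which returns to the route at 25.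

**Further compounds**

F1 | step 4 | 3-methylcyclobut-2-en-1-one | O=C1C=C(C)C1
F2 | step 4 | 3-methoxy-2,5-dimethylphenol | COc1cc(C)cc(O)c1C
F3 | step 2 | 6,6-dichloro-3-methoxy-2,5-dimethylcyclohexa-2,4-dien-1-one | COC1=C(C)C(=O)C(Cl)(Cl)C(C)=C1
F4 | step 10 | 3-chloro-6-methoxy-2,5-dimethyl-4-(triisopropylsilyloxy)benzoic trifluoroacetic anhydride | COc1c(C(=O)OC(=O)C(F)(F)F)c(C)c(Cl)c(O[Si](C(C)C)(C(C)C)C(C)C)c1C
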